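**Plan** (chroman numbering O1, C2, C3, C4, C4a, C5–C8, C8a; side chain numbered from the acid carbon)

1. Retrosynthetic cuts, in order: the acid C–O bond (ethyl ester); C7–OH (from C7–H); C4–C4a, which opens the dihydropyran ring to an ortho-bromoaryl tertiary allylic ether; O1–C2 (2-bromo-3-methylphenol plus an allylic carbonate); the (2Z) C=C of the enoate (aldehyde plus phosphonate); the aldehyde carbon goes back to the terminal alkene of (2E,6E)-farnesol.
2. Forward: the chain is made first from farnesol (terminal bromohydrin, epoxide, cleavage, Z-olefination) and joined to the phenol through O1–C2; the only ring formed is the dihydropyran ring, closed at C4–C4a; the C7 hydroxyl and the free acid come last.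
3. Enabling feature: C2 is a fully substituted carbon bearing O1, CH3 and the two-carbon bridge C3–C4, which is a hydroborated vinyl group of a tertiary allylic aryl ether; C4a is the arene carbon ortho to O1 and next to the C5 methyl, where a bromine is present in a commercial phenol; C7 is the only ring C–H flanked by two C–H.
4. Stereochemistry: C2 (R) from ligand-controlled palladium-catalysed asymmetric allylic etherification; (6E) from farnesol; (2Z) from a Still–Gennari olefination.

Key step: step 7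

Assumption: in step 6 the (R,R)-ligand is written on the assumption that it gives the (R)-ether from the (10E)-carbonate; if the sense is the opposite, the (S,S)-ligand is used and nothing else changes.

**Route**

Step 1
Reactants: 1 (2E,6E)-farnesol
Product: 2 (2E,6E)-3,7,11-trimethyldodeca-2,6,10-trien-1-yl methyl carbonate
Conditions: ClCO2Me (1.5 equiv), pyridine, DMAP (cat.), CH2Cl2, 0 °C to rt
Reagents that add atoms: methyl chloroformate, COC(=O)Cl
Why: Acylation of the primary allylic alcohol gives the allylic methyl carbonate, which is the ionisable group for step 6 and also deactivates the C2=C3 alkene toward step 2.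

Step 2
Reactants: 2 (2E,6E)-3,7,11-trimethyldodeca-2,6,10-trien-1-yl methyl carbonate
Product: 3 (2E,6E)-10-bromo-11-hydroxy-3,7,11-trimethyldodeca-2,6-dien-1-yl methyl carbonate (racemic at C10)
Conditions: NBS (1.1 equiv), THF/H2O, 0 °C
Reagents that add atoms: N-bromosuccinimide, O=C1CCC(=O)N1Br; water, O
Why: Markovnikov bromohydrin formation should occur at the terminal trisubstituted alkene, the most exposed one in aqueous THF (C2=C3 is deactivated by the carbonate), with water opening the bromonium ion at the tertiary carbon; the racemic stereocenter is removed in step 4.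

Step 3
Reactants: 3 (2E,6E)-10-bromo-11-hydroxy-3,7,11-trimethyldodeca-2,6-dien-1-yl methyl carbonate
Product: 4 (2E,6E)-9-(3,3-dimethyloxiran-2-yl)-3,7-dimethylnona-2,6-dien-1-yl methyl carbonate (racemic)
Conditions: DBU (1.5 equiv), THF, rt
Reagents that add atoms: none
Why: Intramolecular Williamson-type SN2 closure (3-exo-tet) of the tertiary alcohol onto the secondary bromide should give the epoxide, and the non-nucleophilic amidine base leaves the carbonate intact.

Step 4
Reactants: 4 (2E,6E)-9-(3,3-dimethyloxiran-2-yl)-3,7-dimethylnona-2,6-dien-1-yl methyl carbonate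
Product: 5 (2E,6E)-3,7-dimethyl-10-oxodeca-2,6-dien-1-yl methyl carbonate
Conditions: H5IO6 (1.2 equiv), THF/Et2O, 0 °C
Reagents that add atoms: none
Why: Periodic acid opens the trisubstituted epoxide (water entering at the tertiary carbon) and cleaves the resulting glycol in the same pot (Malaprade-type cleavage) to the aldehyde and acetone, the remaining alkenes being inert to periodate.

Step 5
Reactants: 5 (2E,6E)-3,7-dimethyl-10-oxodeca-2,6-dien-1-yl methyl carbonate; 6 ethyl 2-[bis(2,2,2-trifluoroethoxy)phosphoryl]propanoate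
Product: 7 ethyl (2Z,6E,10E)-12-[(methoxycarbonyl)oxy]-2,6,10-trimethyldodeca-2,6,10-trienoate
Conditions: 6 (1.2 equiv), KN(SiMe3)2, 18-crown-6, THF, −78 °C; then 5
Reagents that add atoms: none
Why: Still–Gennari variant of the Horner–Wadsworth–Emmons olefination, in which the electron-poor phosphonate with a dissociated potassium counter-ion eliminates faster than its adducts equilibrate, so the kinetic (Z)-trisubstituted enoate should form.

Step 6
Reactants: 7 ethyl (2Z,6E,10E)-12-[(methoxycarbonyl)oxy]-2,6,10-trimethyldodeca-2,6,10-trienoate; 8 2-bromo-3-methylphenol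
Product: 9 ethyl (2Z,6E,10R)-10-(2-bromo-3-methylphenoxy)-2,6,10-trimethyldodeca-2,6,11-trienoate
Conditions: 8 (1.2 equiv), Pd2(dba)3·CHCl3 (2 mol%), N,N'-[(1R,2R)-cyclohexane-1,2-diyl]bis[2-(diphenylphosphino)benzamide] (6 mol%), CH2Cl2, rt; chromatography on base-washed silica
Reagents that add atoms: none
Why: Tsuji–Trost asymmetric allylic etherification, in which zerovalent palladium ionises the carbonate (CO2 and methoxide, which deprotonates the phenol) and the phenoxide attacks the more substituted allyl terminus C10 inside the chiral ligand pocket after π–σ–π equilibration through the CH2 terminus, so the ligand sets C10 (the future C2) as R.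

Step 7
Reactants: 9 ethyl (2Z,6E,10R)-10-(2-bromo-3-methylphenoxy)-2,6,10-trimethyldodeca-2,6,11-trienoate
Product: 11 ethyl (2Z,6E)-9-[(2R)-2,5-dimethyl-3,4-dihydro-2H-chromen-2-yl]-2,6-dimethylnona-2,6-dienoate, via B-alkyl-9-BBN adduct 10 (not isolated)
Conditions: 9-BBN (1.5 equiv), THF, 0 °C to rt; then Pd(OAc)2 (5 mol%), SPhos (10 mol%), aq K3PO4 (3 equiv), THF/DMF, 0.01 M, 60 °C
Reagents that add atoms: none
Why: 9-BBN adds anti-Markovnikov to the only monosubstituted alkene (the vinyl group on C10; the two trisubstituted alkenes, one an enoate, and the ester are far slower), placing boron on the terminal carbon, the future C4. Zerovalent palladium then inserts into the C–Br bond at the future C4a, the base-activated borate transfers the primary alkyl group to the arylpalladium bromide, and reductive elimination from the seven-membered palladacycle forms the C4–C4a bond. The closest known reaction type is the one-pot hydroboration/intramolecular B-alkyl Suzuki–Miyaura coupling used to close five- and six-membered rings. The six-membered dihydropyran ring (O1, C2, C3, C4, C4a, C8a) is closed by C(sp3)–C(sp2) bond formation at the ipso carbon of the bromide. No stereocenter is made, and the C2 stereocenter from step 6 takes part in no bond change; the basic conditions below 65 °C avoid ionisation or [3,3] rearrangement of the tertiary aryl ether, which is no longer allylic after hydroboration. The step needs chemoselectivity among three alkenes (steric demand of 9-BBN), regioselectivity on the arene (fixed by the bromine between O1 and the methyl group) and cyclisation over intermolecular coupling (high dilution, fast reductive elimination with the biaryl phosphine).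

Step 8
Reactants: 11 ethyl (2Z,6E)-9-[(2R)-2,5-dimethyl-3,4-dihydro-2H-chromen-2-yl]-2,6-dimethylnona-2,6-dienoate
Product: 13 ethyl (2Z,6E)-9-[(2R)-7-hydroxy-2,5-dimethyl-3,4-dihydro-2H-chromen-2-yl]-2,6-dimethylnona-2,6-dienoate, via C7 pinacol boronate 12 (not isolated)
Conditions: [Ir(cod)(OMe)]2 (2 mol%), 4,4'-di-tert-butyl-2,2'-bipyridine (4 mol%), B2pin2 (0.6 equiv), THF, 60 °C; then NaBO3·4H2O (3 equiv), THF/H2O, rt
Reagents that add atoms: sodium perborate tetrahydrate, [Na+].[Na+].O[B-]1(O)OO[B-](O)(O)OO1 (anhydrous dimeric salt)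
Why: Sterically controlled iridium-catalysed arene C–H borylation should take the only aromatic C–H without an ortho substituent (C7; C6 is ortho to the C5 methyl, C8 ortho to O1), trisubstituted alkenes and the ester being tolerated, and perborate oxidation of the aryl boronate (1,2-shift of aryl from boron to oxygen) gives the phenol without epoxidising the alkenes.

Step 9
Reactants: 13 ethyl (2Z,6E)-9-[(2R)-7-hydroxy-2,5-dimethyl-3,4-dihydro-2H-chromen-2-yl]-2,6-dimethylnona-2,6-dienoate
Product: 14 (2Z,6E)-9-[(2R)-7-hydroxy-2,5-dimethyl-3,4-dihydro-2H-chromen-2-yl]-2,6-dimethylnona-2,6-dienoic acid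
Conditions: LiOH·H2O (5 equiv), THF/EtOH/H2O, 40 °C; then 1 M HCl, 0 °C
Reagents that add atoms: lithium hydroxide, [Li+].[OH-]
Why: Saponification (acyl–oxygen cleavage by hydroxide) and acidification should give the acid, since the (Z)-enoate has no isomerisation pathway under these conditions and the tertiary chroman ether tolerates base and brief dilute acid.

**Compound list**

1 | (2E,6E)-farnesol | CC(C)=CCC/C(C)=C/CC/C(C)=C/CO | starting material
2 | (2E,6E)-3,7,11-trimethyldodeca-2,6,10-trien-1-yl methyl carbonate | CC(C)=CCC/C(C)=C/CC/C(C)=C/COC(=O)OC | intermediate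
3 | (2E,6E)-10-bromo-11-hydroxy-3,7,11-trimethyldodeca-2,6-dien-1-yl methyl carbonate (racemic) | CC(C)(O)C(Br)CC/C(C)=C/CC/C(C)=C/COC(=O)OC | intermediate
4 | (2E,6E)-9-(3,3-dimethyloxiran-2-yl)-3,7-dimethylnona-2,6-dien-1-yl methyl carbonate (racemic) | CC1(C)OC1CC/C(C)=C/CC/C(C)=C/COC(=O)OC | intermediate
5 | (2E,6E)-3,7-dimethyl-10-oxodeca-2,6-dien-1-yl methyl carbonate | O=CCC/C(C)=C/CC/C(C)=C/COC(=O)OC | intermediate
6 | ethyl 2-[bis(2,2,2-trifluoroethoxy)phosphoryl]propanoate | CCOC(=O)C(C)P(=O)(OCC(F)(F)F)OCC(F)(F)F | starting material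
7 | ethyl (2Z,6E,10E)-12-[(methoxycarbonyl)oxy]-2,6,10-trimethyldodeca-2,6,10-trienoate | C/C(=C/CC/C(C)=C/CC/C(C)=C/COC(=O)OC)C(=O)OCC | intermediate
8 | 2-bromo-3-methylphenol | Cc1cccc(O)c1Br | starting material
9 | ethyl (2Z,6E,10R)-10-(2-bromo-3-methylphenoxy)-2,6,10-trimethyldodeca-2,6,11-trienoate | C/C(=C/CC/C(C)=C/CC[C@](C)(C=C)Oc1c(Br)c(C)ccc1)C(=O)OCC | intermediate
10 | ethyl (2Z,6E,10S)-12-(9-borabicyclo[3.3.1]nonan-9-yl)-10-(2-bromo-3-methylphenoxy)-2,6,10-trimethyldodeca-2,6-dienoate (same spatial arrangement as 9; the descriptor changes because the boron-bearing arm ranks below the chain) | C/C(=C/CC/C(C)=C/CC[C@](C)(CCB1C2CCCC1CCC2)Oc1c(Br)c(C)ccc1)C(=O)OCC | intermediate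
11 | ethyl (2Z,6E)-9-[(2R)-2,5-dimethyl-3,4-dihydro-2H-chromen-2-yl]-2,6-dimethylnona-2,6-dienoate | C/C(=C/CC/C(C)=C/CC[C@]1(C)CCc2c(C)cccc2O1)C(=O)OCC | intermediate
12 | ethyl (2Z,6E)-9-[(2R)-2,5-dimethyl-7-(4,4,5,5-tetramethyl-1,3,2-dioxaborolan-2-yl)-3,4-dihydro-2H-chromen-2-yl]-2,6-dimethylnona-2,6-dienoate | C/C(=C/CC/C(C)=C/CC[C@]1(C)CCc2c(C)cc(B3OC(C)(C)C(C)(C)O3)cc2O1)C(=O)OCC | intermediate
13 | ethyl (2Z,6E)-9-[(2R)-7-hydroxy-2,5-dimethyl-3,4-dihydro-2H-chromen-2-yl]-2,6-dimethylnona-2,6-dienoate | C/C(=C/CC/C(C)=C/CC[C@]1(C)CCc2c(C)cc(O)cc2O1)C(=O)OCC | intermediate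
14 | (2Z,6E)-9-[(2R)-7-hydroxy-2,5-dimethyl-3,4-dihydro-2H-chromen-2-yl]-2,6-dimethylnona-2,6-dienoic acid | C/C(=C/CC/C(C)=C/CC[C@]1(C)CCc2c(C)cc(O)cc2O1)C(=O)O | target

Total step count: 9. Longest linear sequence: 9 steps (1 to 14).

**Steps most likely to fail**

Step 6. Enantioface control may be incomplete, the phenoxide may attack the unsubstituted allyl terminus, and the tertiary allylic ether may be re-ionised by zerovalent palladium; all are aggravated by the hindered, weakly nucleophilic ortho-bromophenoxide. The fallback sets out from 7 and returns at 9; it takes the stereocenter from an epoxidation and makes the O–aryl bond by arylation of a tertiary alkoxide. Ethanolysis of the carbonate (K2CO3, EtOH, rt) gives ethyl (2Z,6E,10E)-12-hydroxy-2,6,10-trimethyldodeca-2,6,10-trienoate F1. Sharpless asymmetric epoxidation (Ti(OiPr)4, D-(−)-diethyl tartrate, tBuOOH, 4 Å sieves, CH2Cl2, −20 °C) gives ethyl (2Z,6E)-9-[(2R,3R)-3-(hydroxymethyl)-2-methyloxiran-2-yl]-2,6-dimethylnona-2,6-dienoate F2. Iodination (I2, PPh3, imidazole) gives ethyl (2Z,6E)-9-[(2R,3S)-3-(iodomethyl)-2-methyloxiran-2-yl]-2,6-dimethylnona-2,6-dienoate F3. Reductive opening with Zn dust in EtOH/AcOH gives ethyl (2Z,6E,10R)-10-hydroxy-2,6,10-trimethyldodeca-2,6,11-trienoate F4, the C–O bond of the stereocenter staying intact. Its sodium alkoxide (NaH, toluene, rt) is arylated with (2-bromo-3-methylphenyl)(2,4,6-trimethoxyphenyl)iodonium 4-methylbenzenesulfonate F5 (one pot from commercial 2-bromo-1-iodo-3-methylbenzene: mCPBA, TsOH·H2O, then 1,3,5-trimethoxybenzene) to give 9.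

Step 8. Borylation at C8 next to the ring oxygen may compete with C7, and iridium hydride species may add to or isomerise the alkenes. The fallback sets out from 7 and returns at 13; it brings the C7 oxygen in with the phenol. NBS bromination of commercial 3,5-dimethoxytoluene gives 2-bromo-1,5-dimethoxy-3-methylbenzene F6, and BBr3 (CH2Cl2) gives 4-bromo-5-methylbenzene-1,3-diol F7. Silylation of the less hindered hydroxyl (iPr3SiCl, imidazole, DMF) gives 2-bromo-3-methyl-5-[(triisopropylsilyl)oxy]phenol F8. Etherification of 7 with it under the conditions of step 6 gives ethyl (2Z,6E,10R)-10-{2-bromo-3-methyl-5-[(triisopropylsilyl)oxy]phenoxy}-2,6,10-trimethyldodeca-2,6,11-trienoate F9. Hydroboration gives ethyl (2Z,6E,10S)-12-(9-borabicyclo[3.3.1]nonan-9-yl)-10-{2-bromo-3-methyl-5-[(triisopropylsilyl)oxy]phenoxy}-2,6,10-trimethyldodeca-2,6-dienoate F10 (not isolated), and coupling as in step 7 gives ethyl (2Z,6E)-9-{(2R)-2,5-dimethyl-7-[(triisopropylsilyl)oxy]-3,4-dihydro-2H-chromen-2-yl}-2,6-dimethylnona-2,6-dienoate F11. Bu4NF (THF, 0 °C) then gives 13.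

Step 7. Transmetalation of the alkylborane at the doubly ortho-flanked arylpalladium centre may lag behind protodeboronation, β-hydride elimination and intermolecular coupling, and the aqueous base may hydrolyse the ester. The fallback sets out from 9 and returns at 11; it replaces the borane coupling by an anhydrous organozinc cyclisation. Hydroboration to 10 as before and oxidation (NaBO3·4H2O, THF/H2O) give ethyl (2Z,6E,10R)-10-(2-bromo-3-methylphenoxy)-12-hydroxy-2,6,10-trimethyldodeca-2,6-dienoate F12. Iodination (I2, PPh3, imidazole) gives ethyl (2Z,6E,10R)-10-(2-bromo-3-methylphenoxy)-12-iodo-2,6,10-trimethyldodeca-2,6-dienoate F13. Zinc insertion into the primary C–I bond (Zn dust, LiCl, THF) and intramolecular Negishi coupling (Pd(OAc)2, SPhos, THF, 50 °C, high dilution) give 11.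

**Further compounds**

F1 | step 6 | ethyl (2Z,6E,10E)-12-hydroxy-2,6,10-trimethyldodeca-2,6,10-trienoate | C/C(=C/CC/C(C)=C/CC/C(C)=C/CO)C(=O)OCC
F2 | step 6 | ethyl (2Z,6E)-9-[(2R,3R)-3-(hydroxymethyl)-2-methyloxiran-2-yl]-2,6-dimethylnona-2,6-dienoate | C/C(=C/CC/C(C)=C/CC[C@@]1(C)O[C@@H]1CO)C(=O)OCC
F3 | step 6 | ethyl (2Z,6E)-9-[(2R,3S)-3-(iodomethyl)-2-methyloxiran-2-yl]-2,6-dimethylnona-2,6-dienoate | C/C(=C/CC/C(C)=C/CC[C@@]1(C)O[C@@H]1CI)C(=O)OCC
F4 | step 6 | ethyl (2Z,6E,10R)-10-hydroxy-2,6,10-trimethyldodeca-2,6,11-trienoate | C/C(=C/CC/C(C)=C/CC[C@@](C)(O)C=C)C(=O)OCC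
F5 | step 6 | (2-bromo-3-methylphenyl)(2,4,6-trimethoxyphenyl)iodonium 4-methylbenzenesulfonate | Cc1cccc([I+]c2c(OC)cc(OC)cc2OC)c1Br.Cc1ccc(S(=O)(=O)[O-])cc1
F6 | step 8 | 2-bromo-1,5-dimethoxy-3-methylbenzene | COc1cc(C)c(Br)c(OC)c1
F7 | step 8 | 4-bromo-5-methylbenzene-1,3-diol | Cc1cc(O)cc(O)c1Br
F8 | step 8 | 2-bromo-3-methyl-5-[(triisopropylsilyl)oxy]phenol | Cc1cc(O[Si](C(C)C)(C(C)C)C(C)C)cc(O)c1Br
F9 | step 8 | ethyl (2Z,6E,10R)-10-{2-bromo-3-methyl-5-[(triisopropylsilyl)oxy]phenoxy}-2,6,10-trimethyldodeca-2,6,11-trienoate | C/C(=C/CC/C(C)=C/CC[C@](C)(C=C)Oc1cc(O[Si](C(C)C)(C(C)C)C(C)C)cc(C)c1Br)C(=O)OCC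
F10 | step 8 | ethyl (2Z,6E,10S)-12-(9-borabicyclo[3.3.1]nonan-9-yl)-10-{2-bromo-3-methyl-5-[(triisopropylsilyl)oxy]phenoxy}-2,6,10-trimethyldodeca-2,6-dienoate | C/C(=C/CC/C(C)=C/CC[C@](C)(CCB1C2CCCC1CCC2)Oc1cc(O[Si](C(C)C)(C(C)C)C(C)C)cc(C)c1Br)C(=O)OCC
F11 | step 8 | ethyl (2Z,6E)-9-{(2R)-2,5-dimethyl-7-[(triisopropylsilyl)oxy]-3,4-dihydro-2H-chromen-2-yl}-2,6-dimethylnona-2,6-dienoate | C/C(=C/CC/C(C)=C/CC[C@]1(C)CCc2c(C)cc(O[Si](C(C)C)(C(C)C)C(C)C)cc2O1)C(=O)OCC
F12 | step 7 | ethyl (2Z,6E,10R)-10-(2-bromo-3-methylphenoxy)-12-hydroxy-2,6,10-trimethyldodeca-2,6-dienoate | C/C(=C/CC/C(C)=C/CC[C@](C)(CCO)Oc1c(Br)c(C)ccc1)C(=O)OCC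
F13 | step 7 | ethyl (2Z,6E,10R)-10-(2-bromo-3-methylphenoxy)-12-iodo-2,6,10-trimethyldodeca-2,6-dienoate | C/C(=C/CC/C(C)=C/CC[C@](C)(CCI)Oc1c(Br)c(C)ccc1)C(=O)OCC
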